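Ring A (C1–C5, C10) is disconnected from ring B by a [4+2] retron across the C5–C10 bond. Ring B, oxygenated at C6 and unsaturated at C7=C8 in the target, corresponds to 2-methoxy-5-methyl-1,4-benzoquinone, whose methyl-bearing C5=C10 alkene serves as dienophile for 4-methylpenta-1,3-diene. One catalytic enantioselective cycloaddition forms C10–C1 and C4–C5, closes ring A with its gem-dimethyl group and fixes the C10 quaternary centre; both partners are purchased. The ring-fusion hydrogen is later reset trans by dissolving-metal reduction, a Claisen rearrangement sets C9 and creates the C7=C8 acid unit, and the butenolide and (R)-ester are added last.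

Key step: step 1

Assumption: labdane numbering is used for the bicyclic core of every intermediate ("decal" = decahydronaphthalene core; ring A C1–C5/C10, ring B C5–C10, methyls on C4 and C10; α/β as in labdanes).
Assumption: the (R)-oxazaborolidinium is expected to add the diene to the α-face of C5=C10, by analogy with its α-C–H-bound acrylate and quinone complexes; should the antipodal adduct form, the (S)-catalyst is used and nothing else changes.

Step 1
Reactants: 1 2-methoxy-5-methyl-1,4-benzoquinone; 2 4-methylpenta-1,3-diene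
Product: 3 cis-fused adduct 7-methoxy-4,4,10β-trimethyl-5βH-decal-2,7-diene-6,9-dione
Conditions: (R)-o-tolyl-CBS oxazaborolidine (20 mol%), Tf2NH (18 mol%), 2 (5 equiv), CH2Cl2 (1 M), −78 → −30 °C, 48 h
Reagents that add atoms: none
Why: The cationic oxazaborolidinium binds the C6 carbonyl oxygen (the carbonyl outside the vinylogous ester) on the lone pair syn to C5–H, so the methyl-bearing C5=C10 alkene is the activated dienophile with C10 as its electrophilic end, and the diene adds in a concerted, asynchronous, endo [4+2] process in which the CH2 terminus bonds to C10 ahead of the CMe2 terminus bonding to C5. The closest known reactions are oxazaborolidinium-catalysed Diels–Alder additions to 2-methoxy- and 2-methylbenzoquinones and the classical methoxytoluquinone–butadiene cycloaddition. Ring A is closed by the cycloaddition itself, as a six-membered annulation onto the C5–C10 edge of ring B, with C10–C1 and C4–C5 formed suprafacially on one quinone face. C10 is controlled by the catalyst, whose aryl group shields one face of the bound alkene, and C5 follows as the cis partner (it is erased in step 2 and reset in step 5). The step needs site selectivity (the methoxy alkene is a deactivated vinylogous ester), regioselectivity (C6-carbonyl activation, reinforced because the alternative would join two fully substituted carbons) and face selectivity (catalyst). The cis-methyl of the diene makes its s-cis conformer scarce, hence the excess diene, high concentration and long reaction time.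

Step 2
Reactants: 3 cis-fused adduct
Product: 4 dienol ether 6-(methoxymethoxy)-7-methoxy-4,4,10β-trimethyldecal-2,5,7-trien-9-one
Conditions: KHMDS, THF, −78 °C; MOMCl, −78 → 0 °C
Reagents that add atoms: chloromethyl methyl ether, COCCl
Why: Enolate O-alkylation: C5–H is the only enolisable position of the C6 ketone and C-alkylation at the neopentyl C5 is blocked, so O6 is protected as a non-migrating acetal and the cis C5 centre is deliberately erased instead of being equilibrated (the trans fusion of a 4,4-dimethyl-6-oxo decalin is not reliably favoured).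

Step 3
Reactants: 4 dienol ether
Product: 6 cross-conjugated dienone 6-(methoxymethoxy)-4,4,10β-trimethyldecal-2,5,8-trien-7-one, via C9 allylic alcohol 5 (not isolated)
Conditions: DIBAL-H (1.5 equiv), CH2Cl2, −78 °C; then 0.5 M HCl, THF, 0 °C
Reagents that add atoms: water, O
Why: 1,2-Reduction of the vinylogous ester carbonyl followed by acid-induced allylic transposition (Stork–Danheiser type): the C9 carbinol ionises to the 7-methoxy-stabilised cation, water adds at C7 and methanol is lost, moving the carbonyl to C7 while the enol acetal on C6 (not on the cation path) survives the brief cold acid.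

Step 4
Reactants: 6 cross-conjugated dienone
Product: 7 enone 6-(methoxymethoxy)-4,4,10β-trimethyldecal-5-en-7-one
Conditions: H2 (1 atm), 10% Pd/C, EtOAc, 23 °C
Reagents that add atoms: none
Why: Catalytic hydrogenation should take the two cis-disubstituted alkenes (C2=C3 and C8=C9, the latter like Δ1 of a steroidal 1,4-dien-3-one) and leave the tetrasubstituted, alkoxy-bearing C5=C6 bond flanked by two quaternary carbons.

Step 5
Reactants: 7 enone
Product: 10 trans-fused ketone 6α-(methoxymethoxy)-4,4,10β-trimethyl-5αH-decalin-7-one, via lithium enolate 8 (not isolated), via 6β-epimeric ketone 9 (not isolated)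
Conditions: Li (3 equiv), NH3(l)/THF, t-BuOH (1 equiv), −78 °C; NH4Cl; then NaOMe (cat.), MeOH, 23 °C
Reagents that add atoms: none
Why: Dissolving-metal enone reduction (Birch type) protonates the β-carbon C5 axially, anti to the 10β-methyl, giving the trans fusion as in 10-methyl-Δ1(9)-octal-2-ones, and base equilibration α to the C7 ketone then places the 6-OMOM group equatorial (6α), away from the syn-axial 4β/10β methyls.

Step 6
Reactants: 10 trans-fused ketone
Product: 12 enone 6α-(methoxymethoxy)-4,4,10β-trimethyl-5αH-decal-8-en-7-one, via trimethylsilyl enol ether 11 (not isolated)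
Conditions: LDA, TMSCl, THF, −78 °C; then Pd(OAc)2 (1.1 equiv), MeCN, 23 °C
Reagents that add atoms: none
Why: Saegusa–Ito dehydrogenation: kinetic deprotonation occurs at the C8 methylene (the tertiary 6β-H is shielded by the axial methyls) and Pd(II) oxidation of the silyl enol ether gives the Δ8 enone.

Step 7
Reactants: 12 enone
Product: 13 iodoenone 8-iodo-6α-(methoxymethoxy)-4,4,10β-trimethyl-5αH-decal-8-en-7-one
Conditions: I2 (2 equiv), pyridine, DMAP (cat.), CH2Cl2, 23 °C
Reagents that add atoms: iodine, II
Why: α-Iodination of a β-unsubstituted enone by amine conjugate addition, enolate iodination and elimination, as established for 4,4-dimethylcyclohex-2-enone.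

Step 8
Reactants: 13 iodoenone
Product: 14 allylic alcohol 8-iodo-6α-(methoxymethoxy)-4,4,10β-trimethyl-5αH-decal-8-en-7β-ol
Conditions: NaBH4, CeCl3·7H2O, MeOH, −78 °C
Reagents that add atoms: none
Why: Luche 1,2-reduction with axial (α-face) hydride delivery, as steroidal Δ4-3-ketones give 3β-ols, should set the temporary 7β-carbinol trans to the 6α-ether.

Step 9
Reactants: 14 allylic alcohol
Product: 15 hydroxy ester 4-methoxybenzyl 7β-hydroxy-6α-(methoxymethoxy)-4,4,10β-trimethyl-5αH-decal-8-ene-8-carboxylate
Conditions: CO (1 atm), Pd(OAc)2 (5 mol%), dppf, 4-methoxybenzyl alcohol (3 equiv), Et3N, DMF, 60 °C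
Reagents that add atoms: carbon monoxide, [C-]#[O+]; 4-methoxybenzyl alcohol, COc1ccc(CO)cc1
Why: Pd-catalysed alkoxycarbonylation of the alkenyl iodide installs C17 as an acid-labile PMB ester; the free secondary alcohol is tolerated.

Step 10
Reactants: 15 hydroxy ester; 16 butyl vinyl ether
Product: 18 aldehyde 4-methoxybenzyl 6α-(methoxymethoxy)-9β-(2-oxoethyl)-4,4,10β-trimethyl-5αH,9αH-decal-7-ene-8-carboxylate, via allyl vinyl ether 17 (not isolated)
Conditions: Pd(TFA)2 (5 mol%), 4,7-diphenyl-1,10-phenanthroline, Et3N (cat.), 16 as solvent, 75 °C; evaporate; then xylene, 160 °C (sealed)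
Reagents that add atoms: none
Why: Transfer vinylation then Claisen rearrangement: the [3,3] shift is suprafacial, so the 7β-oxygen delivers C11 to the β-face of C9 (leaving 9α-H), as 3β-allylic steroid vinyl ethers give 5β-acetaldehydes, and it moves the alkene to C7=C8 in conjugation with the ester.

Step 11
Reactants: 18 aldehyde; 19 diethyl (2-oxooxolan-3-yl)phosphonate
Product: 20 alkylidene lactone 4-methoxybenzyl 6α-(methoxymethoxy)labda-7,12(E)-dien-16,15-olid-17-oate
Conditions: 19, KOtBu, THF, 0 °C; then 18, 0 → 23 °C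
Reagents that add atoms: none
Why: Horner–Wadsworth–Emmons olefination of the aldehyde with the lactone phosphonate anion; the alkene geometry is irrelevant because the next step removes it.

Step 12
Reactants: 20 alkylidene lactone
Product: 21 butenolide 4-methoxybenzyl 6α-(methoxymethoxy)labda-7,13-dien-16,15-olid-17-oate
Conditions: RhCl3·3H2O (10 mol%), EtOH, 80 °C
Reagents that add atoms: none
Why: Rhodium-hydride-mediated alkene isomerisation moves the exocyclic double bond into the ring to give the more stable endocyclic butenolide (known for α-alkylidene butyrolactones); partial loss of MOM or PMB here is harmless because both are removed next.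

Step 13
Reactants: 21 butenolide
Product: 22 hydroxy acid 6α-hydroxylabda-7,13-dien-16,15-olid-17-oic acid
Conditions: TFA, anisole, CH2Cl2/H2O, 0 → 23 °C
Reagents that add atoms: none
Why: Acidolysis: the PMB ester ionises to the 4-methoxybenzyl cation (trapped by anisole) and the MOM acetal is hydrolysed, while the electron-poor allylic C6–O bond, the butenolide and all stereocentres are inert.

Step 14
Reactants: 22 hydroxy acid; 23 (R)-2-methylbutanoic acid
Product: 25 6α-[(2R)-2-methylbutanoyloxy]labda-7,13-dien-16,15-olid-17-oic acid, via (R)-2-methylbutanoic anhydride 24 (not isolated)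
Conditions: 23 (3 equiv), DIC (1.5 equiv), CH2Cl2, 0 °C; then 22, DMAP (cat.), pyridine, 23 °C; aq. NaHCO3, then pH 3
Reagents that add atoms: none
Why: DMAP-catalysed O-acylation by the symmetric anhydride formed in situ; the hindered conjugated C17 carboxyl at most forms a mixed anhydride that the bicarbonate work-up hydrolyses, and the acyl α-centre is not enolised under these conditions.

Compound list
1 | 2-methoxy-5-methyl-1,4-benzoquinone | COC1=CC(=O)C(C)=CC1=O | starting material
2 | 4-methylpenta-1,3-diene | CC(C)=CC=C | starting material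
3 | cis-fused adduct, 7-methoxy-4,4,10β-trimethyl-5βH-decal-2,7-diene-6,9-dione | O=C1C(OC)=CC(=O)[C@@]2(C)CC=CC(C)(C)[C@@H]12 | intermediate
4 | 6-(methoxymethoxy)-7-methoxy-4,4,10β-trimethyldecal-2,5,7-trien-9-one | O=C1C=C(OC)C(OCOC)=C2C(C)(C)C=CC[C@]12C | intermediate
5 | 6-(methoxymethoxy)-7-methoxy-4,4,10β-trimethyldecal-2,5,7-trien-9-ol (C9 epimers) | OC1C=C(OC)C(OCOC)=C2C(C)(C)C=CC[C@]12C | intermediate
6 | 6-(methoxymethoxy)-4,4,10β-trimethyldecal-2,5,8-trien-7-one | O=C1C=C[C@@]2(C)CC=CC(C)(C)C2=C1OCOC | intermediate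
7 | 6-(methoxymethoxy)-4,4,10β-trimethyldecal-5-en-7-one | O=C1CC[C@@]2(C)CCCC(C)(C)C2=C1OCOC | intermediate
8 | lithium 6-(methoxymethoxy)-4,4,10β-trimethyl-5αH-decal-6-en-7-olate | COCOC1=C(O[Li])CC[C@@]2(C)CCCC(C)(C)[C@H]12 | intermediate
9 | 6β-(methoxymethoxy)-4,4,10β-trimethyl-5αH-decalin-7-one | COCO[C@@H]1C(=O)CC[C@@]2(C)CCCC(C)(C)[C@H]12 | intermediate
10 | 6α-(methoxymethoxy)-4,4,10β-trimethyl-5αH-decalin-7-one (trans-fused) | COCO[C@H]1C(=O)CC[C@@]2(C)CCCC(C)(C)[C@H]12 | intermediate
11 | 6α-(methoxymethoxy)-7-(trimethylsilyloxy)-4,4,10β-trimethyl-5αH-decal-7-ene | COCO[C@H]1C(O[Si](C)(C)C)=CC[C@@]2(C)CCCC(C)(C)[C@H]12 | intermediate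
12 | 6α-(methoxymethoxy)-4,4,10β-trimethyl-5αH-decal-8-en-7-one | COCO[C@H]1C(=O)C=C[C@@]2(C)CCCC(C)(C)[C@H]12 | intermediate
13 | 8-iodo-6α-(methoxymethoxy)-4,4,10β-trimethyl-5αH-decal-8-en-7-one | COCO[C@H]1C(=O)C(I)=C[C@@]2(C)CCCC(C)(C)[C@H]12 | intermediate
14 | 8-iodo-6α-(methoxymethoxy)-4,4,10β-trimethyl-5αH-decal-8-en-7β-ol | COCO[C@H]1[C@H](O)C(I)=C[C@@]2(C)CCCC(C)(C)[C@H]12 | intermediate
15 | 4-methoxybenzyl 7β-hydroxy-6α-(methoxymethoxy)-4,4,10β-trimethyl-5αH-decal-8-ene-8-carboxylate | COCO[C@H]1[C@H](O)C(C(=O)OCc3ccc(OC)cc3)=C[C@@]2(C)CCCC(C)(C)[C@H]12 | intermediate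
16 | butyl vinyl ether | C=COCCCC | starting material
17 | 4-methoxybenzyl 6α-(methoxymethoxy)-7β-(vinyloxy)-4,4,10β-trimethyl-5αH-decal-8-ene-8-carboxylate | COCO[C@H]1[C@H](OC=C)C(C(=O)OCc3ccc(OC)cc3)=C[C@@]2(C)CCCC(C)(C)[C@H]12 | intermediate
18 | 4-methoxybenzyl 6α-(methoxymethoxy)-9β-(2-oxoethyl)-4,4,10β-trimethyl-5αH,9αH-decal-7-ene-8-carboxylate | COCO[C@H]1C=C(C(=O)OCc3ccc(OC)cc3)[C@H](CC=O)[C@@]2(C)CCCC(C)(C)[C@H]12 | intermediate
19 | diethyl (2-oxooxolan-3-yl)phosphonate | CCOP(=O)(OCC)C1CCOC1=O | starting material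
20 | 4-methoxybenzyl 6α-(methoxymethoxy)labda-7,12(E)-dien-16,15-olid-17-oate | COCO[C@H]1C=C(C(=O)OCc3ccc(OC)cc3)[C@H](C/C=C4\CCOC4=O)[C@@]2(C)CCCC(C)(C)[C@H]12 | intermediate
21 | 4-methoxybenzyl 6α-(methoxymethoxy)labda-7,13-dien-16,15-olid-17-oate | COCO[C@H]1C=C(C(=O)OCc3ccc(OC)cc3)[C@H](CCC4=CCOC4=O)[C@@]2(C)CCCC(C)(C)[C@H]12 | intermediate
22 | 6α-hydroxylabda-7,13-dien-16,15-olid-17-oic acid | O[C@H]1C=C(C(=O)O)[C@H](CCC2=CCOC2=O)[C@@]2(C)CCCC(C)(C)[C@H]12 | intermediate
23 | (R)-2-methylbutanoic acid | CC[C@@H](C)C(=O)O | starting material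
24 | (R,R)-2-methylbutanoic anhydride | CC[C@@H](C)C(=O)OC(=O)[C@H](C)CC | intermediate
25 | 6α-[(2R)-2-methylbutanoyloxy]labda-7,13-dien-16,15-olid-17-oic acid (CNP0150853.1) | CC[C@@H](C)C(=O)O[C@H]1C=C(C(=O)O)[C@H](CCC2=CCOC2=O)[C@@]2(C)CCCC(C)(C)[C@H]12 | target

Total step count: 14. Longest linear sequence: 14 steps (1 and 2 to 25; 16, 19 and 23 are purchased).

Steps most likely to fail

Step 1. The cis-methyl group keeps the s-cis population of the diene low, so cationic oligomerisation of the diene by the strong Lewis acid, or cycloaddition through a complex bound at the more basic C9 carbonyl, may outrun the organised pathway and erode conversion and enantiomeric purity. The fallback sets out from 1 and uses a far more nucleophilic diene, 4-methyl-2-(triisopropylsilyloxy)penta-1,3-diene F1 (from mesityl oxide, TIPSOTf, Et3N), under the same type of catalysis; its CH2 terminus again bonds to C10 and the silyl enol ether adduct F2 should result. CsF/PhNTf2 converts it into the C2 enol triflate F3, and Pd(OAc)2/PPh3/HCO2H/Bu3N reduction of the triflate comes back to the route at 3. Any C5 epimerisation on the way is irrelevant because step 2 removes that centre.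

Step 10. Vinyl transfer to the doubly flanked 7β-carbinol may stall, and the [3,3] shift has to pass through a boat-like ring B to make the equatorial C7–O bond axial, so thermal elimination or ionisation of the activated allylic ether may compete with rearrangement. The fallback sets out from 15: phenyl isocyanate gives the N-phenylcarbamate F4, and a carbamate-directed syn-SN2′ substitution with a vinylcopper reagent (vinylMgBr, CuI) should deliver the vinyl group to the β-face of C9 with transposition of the alkene, giving the 9β-vinyl 7-ene ester F5. Hydroboration of the terminal alkene with 9-BBN gives the B-alkylborane F6, and B-alkyl Suzuki–Miyaura coupling with commercial 3-bromofuran-2(5H)-one (Pd(dppf)Cl2, Ph3As, Cs2CO3) comes back at 21, bypassing steps 11 and 12.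

Step 12. Double-bond migration may stop at an exo/endo mixture, or the warm acidic ethanol may solvolyse the esters before isomerisation is complete. The fallback sets out from 18: NaBH4 reduction gives the primary alcohol F7, I2/PPh3/imidazole the primary iodide F8, and zinc insertion (Zn, LiCl, THF) the alkylzinc iodide F9. Negishi coupling of the zinc reagent with 3-bromofuran-2(5H)-one (Pd(OAc)2, SPhos) comes back at 21 without passing through 20.

Further compounds
F1 | step 1 | 4-methyl-2-(triisopropylsilyloxy)penta-1,3-diene | C=C(O[Si](C(C)C)(C(C)C)C(C)C)C=C(C)C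
F2 | step 1 | cis-fused adduct bearing a C2 triisopropylsilyl enol ether | O=C1C(OC)=CC(=O)[C@@]2(C)CC(O[Si](C(C)C)(C(C)C)C(C)C)=CC(C)(C)[C@@H]12
F3 | step 1 | cis-fused adduct bearing a C2 enol triflate | O=C1C(OC)=CC(=O)[C@@]2(C)CC(OS(=O)(=O)C(F)(F)F)=CC(C)(C)[C@@H]12
F4 | step 10 | N-phenylcarbamate of 15 | COCO[C@H]1[C@H](OC(=O)Nc3ccccc3)C(C(=O)OCc4ccc(OC)cc4)=C[C@@]2(C)CCCC(C)(C)[C@H]12
F5 | step 10 | 4-methoxybenzyl 6α-(methoxymethoxy)-9β-vinyl-4,4,10β-trimethyl-5αH,9αH-decal-7-ene-8-carboxylate | COCO[C@H]1C=C(C(=O)OCc3ccc(OC)cc3)[C@H](C=C)[C@@]2(C)CCCC(C)(C)[C@H]12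
F6 | step 10 | B-alkyl-9-BBN adduct of F5 | COCO[C@H]1C=C(C(=O)OCc3ccc(OC)cc3)[C@H](CCB4C5CCCC4CCC5)[C@@]2(C)CCCC(C)(C)[C@H]12
F7 | step 12 | 4-methoxybenzyl 9β-(2-hydroxyethyl)-6α-(methoxymethoxy)-4,4,10β-trimethyl-5αH,9αH-decal-7-ene-8-carboxylate | COCO[C@H]1C=C(C(=O)OCc3ccc(OC)cc3)[C@H](CCO)[C@@]2(C)CCCC(C)(C)[C@H]12
F8 | step 12 | 4-methoxybenzyl 9β-(2-iodoethyl)-6α-(methoxymethoxy)-4,4,10β-trimethyl-5αH,9αH-decal-7-ene-8-carboxylate | COCO[C@H]1C=C(C(=O)OCc3ccc(OC)cc3)[C@H](CCI)[C@@]2(C)CCCC(C)(C)[C@H]12
F9 | step 12 | alkylzinc iodide from F8 | COCO[C@H]1C=C(C(=O)OCc3ccc(OC)cc3)[C@H](CC[Zn]I)[C@@]2(C)CCCC(C)(C)[C@H]12
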